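The route rests on cutting ring C of the flavanone at C4: this carbonyl carbon is flanked only by C4a of ring A and by C3, so it can be delivered as carbon monoxide between an aryl iodide and a terminal alkyne. One palladium-catalysed operation joins an iodophenol (ring A, iodine at the future C4a between a free phenol and a MOM (methoxymethyl) ether, prenyl already at the future C8), CO and the ring B arylacetylene, making C4–C4a, C3–C4 and O1–C2 and closing ring C as a flat flavone. The C2 stereocentre is then set by CuH conjugate reduction, and the two MOM groups are removed.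

Key step: step 8

Assumption: (S)-DTBM-SEGPHOS is taken as the ligand antipode whose CuH complex attacks the Re face of C2 of the flavone, which gives (2S); if a pilot reduction shows the opposite sense, the (R) antipode is used under the same conditions.

Step 1
Reactants: 1 5-methoxyresorcinol (5-methoxybenzene-1,3-diol)
Product: 2 2-iodo-5-methoxybenzene-1,3-diol
Conditions: I2 (1.0 equiv), NaHCO3, THF/H2O, 0 °C
Reagents that add atoms: iodine, SMILES II
Why: Electrophilic aromatic iodination of the resorcinol in aqueous bicarbonate should take place at the carbon flanked by both hydroxyls, as is usual for resorcinol and its 5-substituted congeners under these conditions, and slow addition of one equivalent of iodine at 0 °C limits polyiodination.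

Step 2
Reactants: 2 2-iodo-5-methoxybenzene-1,3-diol
Product: 3 2-iodo-5-methoxy-3-(methoxymethoxy)phenol
Conditions: NaH (1.0 equiv), MOMCl (1.0 equiv), DMF, 0 °C
Reagents that add atoms: chloromethyl methyl ether, SMILES COCCl
Why: Williamson-type O-alkylation of the phenoxide with the chloromethyl ether; because the two hydroxyls of 2 are equivalent, mono-protection cannot give a regioisomer, and the statistical by-products (unchanged 2 and the bis-ether) differ enough in polarity from 3 to be removed, 2 being resubmitted.

Step 3
Reactants: 3 2-iodo-5-methoxy-3-(methoxymethoxy)phenol; 4 allyl bromide (3-bromoprop-1-ene)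
Product: 5 2-iodo-5-methoxy-1-(methoxymethoxy)-3-(prop-2-en-1-yloxy)benzene
Conditions: K2CO3, acetone, reflux
Reagents that add atoms: none
Why: Williamson O-allylation of the only remaining phenol is unambiguous and places the allyl group on the oxygen that becomes O1 of ring C.

Step 4
Reactants: 5 2-iodo-5-methoxy-1-(methoxymethoxy)-3-(prop-2-en-1-yloxy)benzene
Product: 7 2-iodo-5-methoxy-3-(methoxymethoxy)-6-(prop-2-en-1-yl)phenol, via ortho-dienone 6 (not isolated)
Conditions: PhNEt2, 185 °C, argon
Reagents that add atoms: none
Why: Aromatic Claisen rearrangement: the [3,3] shift can lead to an enolisable dienone only at the one ortho carbon that bears hydrogen (the other bears iodine), so tautomerisation of 6 should deliver the allyl group next to the freed hydroxyl and nowhere else.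

Step 5
Reactants: 7 2-iodo-5-methoxy-3-(methoxymethoxy)-6-(prop-2-en-1-yl)phenol; 8 2-methyl-2-butene (excess)
Product: 9 2-iodo-5-methoxy-3-(methoxymethoxy)-6-(3-methylbut-2-en-1-yl)phenol
Conditions: second-generation Grubbs catalyst RuCl2(=CHPh)(H2IMes)(PCy3) (3 mol%), 1,4-benzoquinone (10 mol%), CH2Cl2, 35 °C
Reagents that add atoms: none
Why: Olefin cross-metathesis of the terminal allyl group with excess 2-methyl-2-butene is a standard allyl-to-prenyl conversion that tolerates free phenols, aryl iodides and acetals, with propene lost as the driving force.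

Step 6
Reactants: 10 isovanillin (3-hydroxy-4-methoxybenzaldehyde)
Product: 11 4-methoxy-3-(methoxymethoxy)benzaldehyde
Conditions: NaH, MOMCl, DMF, 0 °C → rt
Reagents that add atoms: chloromethyl methyl ether, SMILES COCCl
Why: Williamson-type O-alkylation of the phenoxide of isovanillin protects the 3-hydroxyl as the same acetal used on ring A, so that both come off in one final operation.

Step 7
Reactants: 11 4-methoxy-3-(methoxymethoxy)benzaldehyde
Product: 13 4-ethynyl-1-methoxy-2-(methoxymethoxy)benzene, via diazoalkene 12 (not isolated)
Conditions: dimethyl (1-diazo-2-oxopropyl)phosphonate, K2CO3, MeOH, 0 °C → rt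
Reagents that add atoms: dimethyl (1-diazo-2-oxopropyl)phosphonate (Ohira–Bestmann reagent), SMILES CC(=O)C(=[N+]=[N-])P(=O)(OC)OC
Why: Seyferth–Gilbert homologation with the Ohira–Bestmann reagent: the diazomethylphosphonate anion released by methanolysis olefinates the aldehyde to diazoalkene 12, which loses dinitrogen and rearranges by 1,2-hydrogen shift to the terminal alkyne under conditions mild enough for the acetal.

Step 8
Reactants: 9 2-iodo-5-methoxy-3-(methoxymethoxy)-6-(3-methylbut-2-en-1-yl)phenol; 13 4-ethynyl-1-methoxy-2-(methoxymethoxy)benzene (1.5 equiv); 14 carbon monoxide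
Product: 17 7-methoxy-2-[4-methoxy-3-(methoxymethoxy)phenyl]-5-(methoxymethoxy)-8-(3-methylbut-2-en-1-yl)-4H-chromen-4-one, via ynone 15 (not isolated), via enaminone 16 (not isolated)
Conditions: PdCl2(dppf) (5 mol%), CO (20 bar), Et2NH, 120 °C
Reagents that add atoms: none
Why: The divalent palladium precatalyst should be reduced in the flask to zerovalent palladium, which inserts into the C–I bond of 9, after which CO insertion gives an aroylpalladium species that couples with alkyne 13 to ynone 15, forming C4–C4a and C3–C4. Diethylamine then adds to the ynone to give enaminone 16, and the single free phenol oxygen displaces the amine at C2 by addition–elimination, forming O1–C2. The closest known reaction type is the palladium-catalysed carbonylative Sonogashira annulation of 2-iodophenols with terminal alkynes in a secondary amine, which gives flavones and has been applied to electron-rich, oxygenated iodophenols. Ring C closes in a 6-endo mode (6-endo-dig with respect to the ynone, realised as a 6-endo-trig addition–elimination on the enaminone). No stereocentre is formed, so the product is a flat, configurationally inert flavone. The step needs CO insertion to outrun direct alkynylation and 6-endo to outrun 5-exo closure: the copper-free conditions, the CO pressure and the electron-rich aryl–palladium bond favour the aroyl complex, the secondary amine channels the ynone through the enaminone so that no aurone should form, and the MOM ether on the other ortho oxygen leaves only the phenol next to the prenyl group able to cyclise.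

Step 9
Reactants: 17 7-methoxy-2-[4-methoxy-3-(methoxymethoxy)phenyl]-5-(methoxymethoxy)-8-(3-methylbut-2-en-1-yl)-4H-chromen-4-one
Product: 19 (2S)-7-methoxy-2-[4-methoxy-3-(methoxymethoxy)phenyl]-5-(methoxymethoxy)-8-(3-methylbut-2-en-1-yl)chroman-4-one, via silyl enol ether 18 (not isolated)
Conditions: Cu(OAc)2 (5 mol%), (S)-DTBM-SEGPHOS (5.5 mol%), (EtO)2MeSiH (3 equiv), toluene, 0 °C → rt; then dilute aq HCl, THF, 0 °C
Reagents that add atoms: none
Why: Asymmetric CuH conjugate reduction of a chromone: the monovalent copper hydride carrying the chiral bisphosphine adds hydride to C2 from the Re face under ligand control, which gives the (2S) configuration, and the copper enolate is silylated by the silane to 18, which regenerates CuH, keeps C4 safe from 1,2-reduction and avoids a free enolate that could open ring C and racemise C2; the unactivated prenyl alkene is not touched.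

Step 10
Reactants: 19 (2S)-7-methoxy-2-[4-methoxy-3-(methoxymethoxy)phenyl]-5-(methoxymethoxy)-8-(3-methylbut-2-en-1-yl)chroman-4-one
Product: 21 (2S)-5-hydroxy-2-(3-hydroxy-4-methoxyphenyl)-7-methoxy-8-(3-methylbut-2-en-1-yl)chroman-4-one, via mono-MOM flavanone 20 (not isolated)
Conditions: HCl (2 M in MeOH), rt → 40 °C
Reagents that add atoms: none
Why: Acid-catalysed acetal exchange with methanol removes first the 5-O-MOM group, which lies peri to the C4 carbonyl, and then the ring B MOM group; C2 should keep its configuration because ring opening needs an enolate, and the prenyl group cannot cyclise because its ring neighbours are O1 and the 7-methoxy carbon, neither a free phenol.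

Compound list

1 | 5-methoxyresorcinol (5-methoxybenzene-1,3-diol) | COc1cc(O)cc(O)c1 | starting material
2 | 2-iodo-5-methoxybenzene-1,3-diol | COc1cc(O)c(I)c(O)c1 | intermediate
3 | 2-iodo-5-methoxy-3-(methoxymethoxy)phenol | COCOc1cc(OC)cc(O)c1I | intermediate
4 | allyl bromide (3-bromoprop-1-ene) | C=CCBr | starting material
5 | 2-iodo-5-methoxy-1-(methoxymethoxy)-3-(prop-2-en-1-yloxy)benzene | C=CCOc1cc(OC)cc(OCOC)c1I | intermediate
6 | 2-iodo-5-methoxy-3-(methoxymethoxy)-6-(prop-2-en-1-yl)cyclohexa-2,4-dien-1-one (racemic ortho-dienone) | O=C1C(CC=C)C(OC)=CC(OCOC)=C1I | intermediate (not isolated)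
7 | 2-iodo-5-methoxy-3-(methoxymethoxy)-6-(prop-2-en-1-yl)phenol | C=CCc1c(OC)cc(OCOC)c(I)c1O | intermediate
8 | 2-methyl-2-butene | CC=C(C)C | starting material
9 | 2-iodo-5-methoxy-3-(methoxymethoxy)-6-(3-methylbut-2-en-1-yl)phenol | COCOc1cc(OC)c(CC=C(C)C)c(O)c1I | intermediate
10 | isovanillin (3-hydroxy-4-methoxybenzaldehyde) | COc1ccc(C=O)cc1O | starting material
11 | 4-methoxy-3-(methoxymethoxy)benzaldehyde | COCOc1cc(C=O)ccc1OC | intermediate
12 | 4-(2-diazoethenyl)-1-methoxy-2-(methoxymethoxy)benzene (diazoalkene) | COCOc1cc(C=C=[N+]=[N-])ccc1OC | intermediate (not isolated)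
13 | 4-ethynyl-1-methoxy-2-(methoxymethoxy)benzene | C#Cc1ccc(OC)c(OCOC)c1 | intermediate
14 | carbon monoxide | [C-]#[O+] | starting material
15 | 1-[2-hydroxy-4-methoxy-6-(methoxymethoxy)-3-(3-methylbut-2-en-1-yl)phenyl]-3-[4-methoxy-3-(methoxymethoxy)phenyl]prop-2-yn-1-one (ynone) | COCOc1cc(OC)c(CC=C(C)C)c(O)c1C(=O)C#Cc1ccc(OC)c(OCOC)c1 | intermediate (not isolated)
16 | 3-(diethylamino)-1-[2-hydroxy-4-methoxy-6-(methoxymethoxy)-3-(3-methylbut-2-en-1-yl)phenyl]-3-[4-methoxy-3-(methoxymethoxy)phenyl]prop-2-en-1-one (enaminone, alkene geometry not defined) | CCN(CC)C(=CC(=O)c1c(O)c(CC=C(C)C)c(OC)cc1OCOC)c1ccc(OC)c(OCOC)c1 | intermediate (not isolated)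
17 | 7-methoxy-2-[4-methoxy-3-(methoxymethoxy)phenyl]-5-(methoxymethoxy)-8-(3-methylbut-2-en-1-yl)-4H-chromen-4-one | COCOc1cc(OC)c(CC=C(C)C)c2oc(-c3ccc(OC)c(OCOC)c3)cc(=O)c12 | intermediate
18 | (2S)-4-{[diethoxy(methyl)silyl]oxy}-7-methoxy-2-[4-methoxy-3-(methoxymethoxy)phenyl]-5-(methoxymethoxy)-8-(3-methylbut-2-en-1-yl)-2H-chromene (silyl enol ether) | COc1ccc([C@@H]2C=C(O[Si](C)(OCC)OCC)c3c(OCOC)cc(OC)c(CC=C(C)C)c3O2)cc1OCOC | intermediate (not isolated)
19 | (2S)-7-methoxy-2-[4-methoxy-3-(methoxymethoxy)phenyl]-5-(methoxymethoxy)-8-(3-methylbut-2-en-1-yl)chroman-4-one | COc1ccc([C@@H]2CC(=O)c3c(OCOC)cc(OC)c(CC=C(C)C)c3O2)cc1OCOC | intermediate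
20 | (2S)-5-hydroxy-7-methoxy-2-[4-methoxy-3-(methoxymethoxy)phenyl]-8-(3-methylbut-2-en-1-yl)chroman-4-one | COc1ccc([C@@H]2CC(=O)c3c(O)cc(OC)c(CC=C(C)C)c3O2)cc1OCOC | intermediate (not isolated)
21 | (2S)-5-hydroxy-2-(3-hydroxy-4-methoxyphenyl)-7-methoxy-8-(3-methylbut-2-en-1-yl)chroman-4-one | COc1ccc([C@@H]2CC(=O)c3c(O)cc(OC)c(CC=C(C)C)c3O2)cc1O | target

Total step count: 10. Longest linear sequence: 8 steps (steps 1 to 5, then 8 to 10); steps 6 and 7 form the two-step alkyne branch.

Steps most likely to fail

First, step 8. The hindered, electron-rich C–I bond may add slowly to palladium. The aryl–palladium species may couple with the alkyne before CO inserts, which leads on to a benzofuran. The aroylpalladium species may also be captured by diethylamine as an amide. The fallback supplies C4 as a formyl carbon instead of CO and closes ring C in a separate operation. It sets out from 9: treatment with n-BuLi (2.2 equiv, THF, −78 °C; deprotonation of the phenol, then iodine–lithium exchange) and quenching with DMF should give 2-hydroxy-4-methoxy-6-(methoxymethoxy)-3-(3-methylbut-2-en-1-yl)benzaldehyde F1. Addition of 13, deprotonated with n-BuLi (2.2 equiv, THF, −78 → 0 °C), should give racemic 1-[2-hydroxy-4-methoxy-6-(methoxymethoxy)-3-(3-methylbut-2-en-1-yl)phenyl]-3-[4-methoxy-3-(methoxymethoxy)phenyl]prop-2-yn-1-ol F2. Oxidation with MnO2 (CH2Cl2, rt) should give ynone 15, and warming 15 with Et2NH in EtOH should close ring C through enaminone 16. The fallback comes back to the route at flavone 17.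

Second, step 9. Facial selectivity at C2 may be poor, the doubly oxygenated vinylogous ester may react sluggishly with the bulky chiral catalyst, or enantiomeric purity may erode through ring opening of an enolate. The fallback replaces asymmetric induction by resolution. It sets out from 17: reduction with an achiral, more reactive CuH catalyst (Cu(OAc)2, 1,2-bis(diphenylphosphino)benzene, (EtO)2MeSiH, toluene, rt) should give the racemic silyl enol ether F3, which dilute aqueous acid should hydrolyse to the racemic flavanone F4. Preparative HPLC on a polysaccharide-carbamate chiral stationary phase should then separate the (2S) enantiomer from the (2R) enantiomer F5. The (2S) enantiomer is 19, where the fallback comes back to the route.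

Third, step 4. At the temperature of the rearrangement, iodine may be lost, the allyl group may migrate onward to the para carbon, or the allylphenol may cyclise. The fallback replaces the sigmatropic shift by direct C-alkylation of a phenoxide. It sets out from 3, which is deprotonated with NaH in toluene (0 °C → rt) and treated with prenyl bromide. In the non-polar medium the tight ion pair should steer the prenyl group to the only free ortho carbon. The fallback comes back to the route at 9, bypassing 5, 6 and 7, and makes no new compound F0. It is kept in reserve because O-alkylation competes.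

Further compounds

F1 | step 8 | 2-hydroxy-4-methoxy-6-(methoxymethoxy)-3-(3-methylbut-2-en-1-yl)benzaldehyde | COCOc1cc(OC)c(CC=C(C)C)c(O)c1C=O
F2 | step 8 | 1-[2-hydroxy-4-methoxy-6-(methoxymethoxy)-3-(3-methylbut-2-en-1-yl)phenyl]-3-[4-methoxy-3-(methoxymethoxy)phenyl]prop-2-yn-1-ol (racemic) | COCOc1cc(OC)c(CC=C(C)C)c(O)c1C(O)C#Cc1ccc(OC)c(OCOC)c1
F3 | step 9 | 4-{[diethoxy(methyl)silyl]oxy}-7-methoxy-2-[4-methoxy-3-(methoxymethoxy)phenyl]-5-(methoxymethoxy)-8-(3-methylbut-2-en-1-yl)-2H-chromene (racemic silyl enol ether) | COc1ccc(C2C=C(O[Si](C)(OCC)OCC)c3c(OCOC)cc(OC)c(CC=C(C)C)c3O2)cc1OCOC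
F4 | step 9 | 7-methoxy-2-[4-methoxy-3-(methoxymethoxy)phenyl]-5-(methoxymethoxy)-8-(3-methylbut-2-en-1-yl)chroman-4-one (racemic flavanone) | COc1ccc(C2CC(=O)c3c(OCOC)cc(OC)c(CC=C(C)C)c3O2)cc1OCOC
F5 | step 9 | (2R)-7-methoxy-2-[4-methoxy-3-(methoxymethoxy)phenyl]-5-(methoxymethoxy)-8-(3-methylbut-2-en-1-yl)chroman-4-one | COc1ccc([C@H]2CC(=O)c3c(OCOC)cc(OC)c(CC=C(C)C)c3O2)cc1OCOC
F0 | step 4 | none | none
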